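**Retrosynthetic overview**

1. Target 21 comes from 20 by exchanging the last ring methoxy group (a vinylogous ester) for OOH, and 20 from 19 by half-saponification. The 2,5-dimethoxy-1,4-benzoquinone comes from oxidation of the central tetramethoxybenzene ring of 17, so the quinone ring is unveiled last.
2. The strategy rests on the prenyl groups at indole C5, a benzenoid carbon that an indole does not offer for alkylation. In a 4-oxo-4,5,6,7-tetrahydroindole the same carbon is the α-carbon of the C4 ketone, so 14 comes from 11 by C5 enolate prenylation. The benzenoid rings of 17 are then formed from 14 by C4 reduction, dehydration and dehydrogenation.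
3. Both pyrrole rings (N1–C7a and C3–C3a of each) come from a twofold Knorr-type condensation of the bis(aminoacetyl)arene 7 with two molecules of cyclohexane-1,3-dione 8. These are the first rings formed, each on a saturated six-membered ring.
4. 7 comes from 1,2,4,5-tetramethoxybenzene 1 by dibromination, double Br/Li exchange and acylation with two molecules of the Boc-glycine Weinreb amide 3.

Key step: step 4

Assumption: every twofold transformation is run on both identical halves in one operation and half-converted species are not counted as separate compounds; where such a step consumes two molecules of a numbered compound, the Reactants line says so and the second molecule is also entered under "Reagents that add atoms"; the C4/C5 stereocentres of the tetrahydroindole stage are transient diastereomer mixtures, and the target has no stereocentre.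

**Route**

Step 1
Reactants: 1 1,2,4,5-tetramethoxybenzene
Product: 2 1,4-dibromo-2,3,5,6-tetramethoxybenzene
Conditions: N-bromosuccinimide (2.1 equiv), MeCN, 0 °C to rt, dark
Reagents that add atoms: N-bromosuccinimide, O=C1CCC(=O)N1Br
Why: Electrophilic aromatic bromination; the two remaining ring C–H positions are each flanked by two methoxy groups and are the only sites available, so twofold substitution should be unambiguous.

Step 2
Reactants: 2 1,4-dibromo-2,3,5,6-tetramethoxybenzene; 3 N-Boc-glycine N-methoxy-N-methylamide (two molecules)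
Product: 6 1,4-bis(N-Boc-aminoacetyl)-2,3,5,6-tetramethoxybenzene, via dilithio arene 4 (not isolated), via N-chloromagnesio Weinreb amide 5 (not isolated)
Conditions: 2, t-BuLi (4.2 equiv), THF, −78 °C; separately 3 (2.5 equiv), i-PrMgCl (2.5 equiv), THF, −20 °C; combine at −78 °C, warm to 0 °C; cold 1 M HCl quench
Reagents that add atoms: N-Boc-glycine N-methoxy-N-methylamide (second molecule of 3), CON(C)C(=O)CNC(=O)OC(C)(C)C
Why: Twofold bromine–lithium exchange followed by Weinreb ketone synthesis, each aryllithium carbon taking up one molecule of the amide; the carbamate N–H is removed beforehand with i-PrMgCl so that it cannot protonate the aryllithium, and the chelated tetrahedral adduct should stop each addition at the ketone stage.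

Step 3
Reactants: 6 1,4-bis(N-Boc-aminoacetyl)-2,3,5,6-tetramethoxybenzene
Product: 7 1,4-bis(aminoacetyl)-2,3,5,6-tetramethoxybenzene bis-hydrochloride
Conditions: 4 M HCl in dioxane, CH2Cl2, 0 °C to rt; salt collected by filtration
Reagents that add atoms: hydrogen chloride, Cl
Why: Acidolysis of the tert-butyl carbamates; the aminoketone is kept as its ammonium salt, in which form it cannot self-condense.

Step 4
Reactants: 7 1,4-bis(aminoacetyl)-2,3,5,6-tetramethoxybenzene bis-hydrochloride; 8 cyclohexane-1,3-dione (two molecules)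
Product: 10 3,3'-(2,3,5,6-tetramethoxy-1,4-phenylene)bis(1,5,6,7-tetrahydro-4H-indol-4-one), via bis-enaminone 9 (not isolated)
Conditions: 8 (5 equiv), NaOAc (2.2 equiv, added in portions), AcOH/H2O 1:1, 60 °C, then reflux
Reagents that add atoms: cyclohexanedione (second molecule of 8), O=C1CCCC(=O)C1
Why: Sodium acetate frees each primary amine from its hydrochloride in the presence of a large excess of the dione, so that it should condense with a dione carbonyl to the vinylogous amide 9 (N1–C7a) before two aminoketone units can combine to a dihydropyrazine; once nitrogen is part of the enaminone it is no longer nucleophilic enough to dimerise. On heating in acetic acid the enaminone α-carbon should add to the aryl ketone carbonyl and the resulting carbinol lose water to the aromatic pyrrole (C3–C3a); this is the Knorr-type condensation of α-aminoketones with cyclohexane-1,3-diones, the standard entry to 3-substituted 4-oxo-4,5,6,7-tetrahydroindoles, here run twice on one arene with one dione molecule per arm. Each pyrrole ring closes by a 5-exo-trig aldol-type attack with the enaminone C=C inside the forming ring, a geometry that pyrrole syntheses of this kind tolerate because the subsequent dehydration to the aromatic ring is irreversible. No stereocentre is formed. The step needs the aryl group at C3 and not at C2, and this is fixed by the connectivity of the aminoketone (nitrogen sits on the CH2 that becomes C2, the aryl ketone carbon becomes C3), while the symmetrical dione offers only one kind of carbonyl and one nucleophilic carbon. The aryl ketone, flanked by two methoxy groups, is hindered but twisted out of conjugation and therefore still electrophilic, so the intramolecular closure should go at reflux.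

Step 5
Reactants: 10 3,3'-(2,3,5,6-tetramethoxy-1,4-phenylene)bis(1,5,6,7-tetrahydro-4H-indol-4-one)
Product: 11 di-tert-butyl 3,3'-(2,3,5,6-tetramethoxy-1,4-phenylene)bis(4-oxo-4,5,6,7-tetrahydro-1H-indole-1-carboxylate)
Conditions: Boc2O (2.5 equiv), DMAP (0.2 equiv), MeCN, rt
Reagents that add atoms: di-tert-butyl dicarbonate, CC(C)(C)OC(=O)OC(=O)OC(C)(C)C
Why: DMAP-catalysed N-acylation of the pyrrole N–H; the carbamate removes the vinylogous-amide character of the C4 ketone, which is needed for clean enolisation and hydride reduction, and later shields the indoles from oxidation.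

Step 6
Reactants: 11 di-tert-butyl 3,3'-(2,3,5,6-tetramethoxy-1,4-phenylene)bis(4-oxo-4,5,6,7-tetrahydro-1H-indole-1-carboxylate); 12 prenyl bromide (two molecules)
Product: 14 di-tert-butyl 3,3'-(2,3,5,6-tetramethoxy-1,4-phenylene)bis[5-(3-methylbut-2-en-1-yl)-4-oxo-4,5,6,7-tetrahydro-1H-indole-1-carboxylate] (mixture of C5/C5' diastereomers), via dilithium bis-enolate 13 (not isolated)
Conditions: LiN(i-Pr)2 (2.3 equiv), THF, −78 °C; then 12 (3 equiv), DMPU, −78 to −30 °C
Reagents that add atoms: prenyl bromide (second molecule of 12), CC(C)=CCBr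
Why: Kinetic lithium enolate alkylation (SN2 on an allylic bromide), each of the two enolates taking one molecule of prenyl bromide; C5 is the only sp3 α-carbon of each C4 ketone because C3a is a pyrrole carbon, so prenyl can enter only there, and the two new C5 stereocentres are left uncontrolled since they are erased in step 8.

Step 7
Reactants: 14 di-tert-butyl 3,3'-(2,3,5,6-tetramethoxy-1,4-phenylene)bis[5-(3-methylbut-2-en-1-yl)-4-oxo-4,5,6,7-tetrahydro-1H-indole-1-carboxylate]
Product: 15 di-tert-butyl 3,3'-(2,3,5,6-tetramethoxy-1,4-phenylene)bis[4-hydroxy-5-(3-methylbut-2-en-1-yl)-4,5,6,7-tetrahydro-1H-indole-1-carboxylate] (mixture of diastereomers)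
Conditions: NaBH4 (4 equiv), MeOH/THF, 0 °C to rt
Reagents that add atoms: none
Why: Borohydride reduction of a ketone that behaves as an aryl ketone once nitrogen carries the carbamate; the C4 carbinol configuration is uncontrolled and irrelevant because C4 becomes sp2 in the next step.

Step 8
Reactants: 15 di-tert-butyl 3,3'-(2,3,5,6-tetramethoxy-1,4-phenylene)bis[4-hydroxy-5-(3-methylbut-2-en-1-yl)-4,5,6,7-tetrahydro-1H-indole-1-carboxylate]
Product: 16 di-tert-butyl 3,3'-(2,3,5,6-tetramethoxy-1,4-phenylene)bis[5-(3-methylbut-2-en-1-yl)-6,7-dihydro-1H-indole-1-carboxylate]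
Conditions: TsOH·H2O (5 mol %), toluene, 50 °C; crude product taken on directly
Reagents that add atoms: none
Why: Acid-catalysed E1 dehydration through a pyrrole-stabilised C4 cation; C5–H is the only β-hydrogen, so the C4=C5 alkene of the 6,7-dihydroindole should be the sole outcome from every diastereomer.

Step 9
Reactants: 16 di-tert-butyl 3,3'-(2,3,5,6-tetramethoxy-1,4-phenylene)bis[5-(3-methylbut-2-en-1-yl)-6,7-dihydro-1H-indole-1-carboxylate]
Product: 17 di-tert-butyl 3,3'-(2,3,5,6-tetramethoxy-1,4-phenylene)bis[5-(3-methylbut-2-en-1-yl)-1H-indole-1-carboxylate]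
Conditions: DDQ (2.2 equiv), CH2Cl2, 0 °C to rt
Reagents that add atoms: none
Why: Dehydrogenative aromatisation with DDQ (hydride abstraction from the C6/C7 methylene positions, then proton loss), driven by formation of the benzenoid ring and expected to be faster at 0 °C than oxidation at the prenyl groups.

Step 10
Reactants: 17 di-tert-butyl 3,3'-(2,3,5,6-tetramethoxy-1,4-phenylene)bis[5-(3-methylbut-2-en-1-yl)-1H-indole-1-carboxylate]
Product: 18 di-tert-butyl 3,3'-(2,5-dimethoxy-3,6-dioxocyclohexa-1,4-diene-1,4-diyl)bis[5-(3-methylbut-2-en-1-yl)-1H-indole-1-carboxylate]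
Conditions: (NH4)2Ce(NO3)6 (2.5 equiv), MeCN/H2O, 0 °C, short reaction time
Reagents that add atoms: water, O
Why: Oxidative demethylation of a hydroquinone dimethyl ether unit by (NH4)2Ce(NO3)6; the tetramethoxybenzene core has the lowest oxidation potential in the molecule while the N-Boc indoles are deactivated, and water attacks the arene radical cation at two para methoxy-bearing carbons to give the 2,5-dimethoxy-1,4-benzoquinone.

Step 11
Reactants: 18 di-tert-butyl 3,3'-(2,5-dimethoxy-3,6-dioxocyclohexa-1,4-diene-1,4-diyl)bis[5-(3-methylbut-2-en-1-yl)-1H-indole-1-carboxylate]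
Product: 19 2,5-dimethoxy-3,6-bis[5-(3-methylbut-2-en-1-yl)-1H-indol-3-yl]-1,4-benzoquinone
Conditions: NaOMe (0.3 equiv), MeOH/THF, 0 °C to rt
Reagents that add atoms: none
Why: Methoxide-catalysed methanolysis of the N-acyl indole carbamates, whose indolide is a good leaving group when conjugated with the quinone; attack of methoxide on the methoxyquinone itself is degenerate.

Step 12
Reactants: 19 2,5-dimethoxy-3,6-bis[5-(3-methylbut-2-en-1-yl)-1H-indol-3-yl]-1,4-benzoquinone
Product: 20 2-hydroxy-5-methoxy-3,6-bis[5-(3-methylbut-2-en-1-yl)-1H-indol-3-yl]-1,4-benzoquinone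
Conditions: 0.5 M NaOH (1.5 equiv), THF/H2O, rt, monitored; then 1 M HCl
Reagents that add atoms: sodium hydroxide, [Na+].[OH-]
Why: Addition–elimination saponification of one vinylogous methyl ester; the hydroxyquinone anion formed first carries a delocalised negative charge that should slow attack at the second methoxy carbon, as in the half-saponification of symmetrical diesters.

Step 13
Reactants: 20 2-hydroxy-5-methoxy-3,6-bis[5-(3-methylbut-2-en-1-yl)-1H-indol-3-yl]-1,4-benzoquinone
Product: 21 hydroperoxycochliodinol, 2-hydroperoxy-5-hydroxy-3,6-bis[5-(3-methylbut-2-en-1-yl)-1H-indol-3-yl]-1,4-benzoquinone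
Conditions: 30% aq. H2O2 (10 equiv), LiOH·H2O (2.2 equiv), THF/H2O, 0 °C; cold 0.5 M HCl to pH 3, extraction and chromatography below rt
Reagents that add atoms: hydrogen peroxide, OO
Why: Proposed new method: the methoxy-bearing ring carbon of 20 is the β-carbon of a vinylogous ester, so the hydroperoxide anion (an α-effect nucleophile, far more nucleophilic than hydroxide) should add there and expel methoxide, giving the vinylogous peroxy acid, which is deprotonated at once and so protected from further attack; low temperature is meant to hold back nucleophilic epoxidation of the quinone; the closest known reaction types are the perhydrolysis of carboxylic esters to peroxy acids with alkaline hydrogen peroxide and the displacement of leaving groups on 1,4-benzoquinones by oxygen nucleophiles.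

**Compound list**

1 | 1,2,4,5-tetramethoxybenzene | COc1cc(OC)c(OC)cc1OC | starting material
2 | 1,4-dibromo-2,3,5,6-tetramethoxybenzene | COc1c(Br)c(OC)c(OC)c(Br)c1OC | intermediate
3 | N-Boc-glycine N-methoxy-N-methylamide | CON(C)C(=O)CNC(=O)OC(C)(C)C | starting material
4 | 1,4-dilithio-2,3,5,6-tetramethoxybenzene (dilithio arene) | COc1c([Li])c(OC)c(OC)c([Li])c1OC | intermediate
5 | N-chloromagnesio derivative of 3 (N-chloromagnesio Weinreb amide) | CON(C)C(=O)CN([Mg]Cl)C(=O)OC(C)(C)C | intermediate
6 | 1,4-bis(N-Boc-aminoacetyl)-2,3,5,6-tetramethoxybenzene | COc1c(OC)c(C(=O)CNC(=O)OC(C)(C)C)c(OC)c(OC)c1C(=O)CNC(=O)OC(C)(C)C | intermediate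
7 | 1,4-bis(aminoacetyl)-2,3,5,6-tetramethoxybenzene bis-hydrochloride | Cl.Cl.COc1c(OC)c(C(=O)CN)c(OC)c(OC)c1C(=O)CN | intermediate
8 | cyclohexane-1,3-dione | O=C1CCCC(=O)C1 | starting material
9 | 1,4-bis{[(3-oxocyclohex-1-en-1-yl)amino]acetyl}-2,3,5,6-tetramethoxybenzene (bis-enaminone) | COc1c(OC)c(C(=O)CNC2=CC(=O)CCC2)c(OC)c(OC)c1C(=O)CNC1=CC(=O)CCC1 | intermediate
10 | 3,3'-(2,3,5,6-tetramethoxy-1,4-phenylene)bis(1,5,6,7-tetrahydro-4H-indol-4-one) | COc1c(OC)c(c2c[nH]c3c2C(=O)CCC3)c(OC)c(OC)c1c1c[nH]c2c1C(=O)CCC2 | intermediate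
11 | di-tert-butyl 3,3'-(2,3,5,6-tetramethoxy-1,4-phenylene)bis(4-oxo-4,5,6,7-tetrahydro-1H-indole-1-carboxylate) | COc1c(OC)c(c2cn(C(=O)OC(C)(C)C)c3c2C(=O)CCC3)c(OC)c(OC)c1c1cn(C(=O)OC(C)(C)C)c2c1C(=O)CCC2 | intermediate
12 | prenyl bromide (1-bromo-3-methylbut-2-ene) | CC(C)=CCBr | starting material
13 | dilithium bis-enolate of 11 (C4–O–Li, C4=C5 in both rings) | COc1c(OC)c(c2cn(C(=O)OC(C)(C)C)c3c2C(O[Li])=CCC3)c(OC)c(OC)c1c1cn(C(=O)OC(C)(C)C)c2c1C(O[Li])=CCC2 | intermediate
14 | di-tert-butyl 3,3'-(2,3,5,6-tetramethoxy-1,4-phenylene)bis[5-(3-methylbut-2-en-1-yl)-4-oxo-4,5,6,7-tetrahydro-1H-indole-1-carboxylate], mixture of C5/C5' diastereomers | COc1c(OC)c(c2cn(C(=O)OC(C)(C)C)c3c2C(=O)C(CC=C(C)C)CC3)c(OC)c(OC)c1c1cn(C(=O)OC(C)(C)C)c2c1C(=O)C(CC=C(C)C)CC2 | intermediate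
15 | di-tert-butyl 3,3'-(2,3,5,6-tetramethoxy-1,4-phenylene)bis[4-hydroxy-5-(3-methylbut-2-en-1-yl)-4,5,6,7-tetrahydro-1H-indole-1-carboxylate], mixture of diastereomers | COc1c(OC)c(c2cn(C(=O)OC(C)(C)C)c3c2C(O)C(CC=C(C)C)CC3)c(OC)c(OC)c1c1cn(C(=O)OC(C)(C)C)c2c1C(O)C(CC=C(C)C)CC2 | intermediate
16 | di-tert-butyl 3,3'-(2,3,5,6-tetramethoxy-1,4-phenylene)bis[5-(3-methylbut-2-en-1-yl)-6,7-dihydro-1H-indole-1-carboxylate] | COc1c(OC)c(c2cn(C(=O)OC(C)(C)C)c3c2C=C(CC=C(C)C)CC3)c(OC)c(OC)c1c1cn(C(=O)OC(C)(C)C)c2c1C=C(CC=C(C)C)CC2 | intermediate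
17 | di-tert-butyl 3,3'-(2,3,5,6-tetramethoxy-1,4-phenylene)bis[5-(3-methylbut-2-en-1-yl)-1H-indole-1-carboxylate] | COc1c(OC)c(c2cn(C(=O)OC(C)(C)C)c3ccc(CC=C(C)C)cc23)c(OC)c(OC)c1c1cn(C(=O)OC(C)(C)C)c2ccc(CC=C(C)C)cc12 | intermediate
18 | di-tert-butyl 3,3'-(2,5-dimethoxy-3,6-dioxocyclohexa-1,4-diene-1,4-diyl)bis[5-(3-methylbut-2-en-1-yl)-1H-indole-1-carboxylate] | COC1=C(c2cn(C(=O)OC(C)(C)C)c3ccc(CC=C(C)C)cc23)C(=O)C(OC)=C(c2cn(C(=O)OC(C)(C)C)c3ccc(CC=C(C)C)cc23)C1=O | intermediate
19 | 2,5-dimethoxy-3,6-bis[5-(3-methylbut-2-en-1-yl)-1H-indol-3-yl]-1,4-benzoquinone | COC1=C(c2c[nH]c3ccc(CC=C(C)C)cc23)C(=O)C(OC)=C(c2c[nH]c3ccc(CC=C(C)C)cc23)C1=O | intermediate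
20 | 2-hydroxy-5-methoxy-3,6-bis[5-(3-methylbut-2-en-1-yl)-1H-indol-3-yl]-1,4-benzoquinone | COC1=C(c2c[nH]c3ccc(CC=C(C)C)cc23)C(=O)C(O)=C(c2c[nH]c3ccc(CC=C(C)C)cc23)C1=O | intermediate
21 | hydroperoxycochliodinol | CC(C)=CCc1ccc2[nH]cc(C3=C(O)C(=O)C(c4c[nH]c5ccc(CC=C(C)C)cc45)=C(OO)C3=O)c2c1 | target

**Step count and risks**

Total step count: 13. Longest linear sequence: 13 steps (1 to 21).

Steps most likely to fail:

1. Step 13 (proposed new method). Nucleophilic epoxidation of the quinone double bond or oxidative ring cleavage of the hydroxyquinone by alkaline peroxide may outrun the addition–elimination, and the O–O bond of the product may break under the basic conditions. The fallback sets out from 19 and replaces methoxide by chloride as the leaving group. Exhaustive saponification (NaOH, EtOH/H2O, reflux, then HCl) should give cochliodinol F1. Oxalyl chloride with catalytic DMF in CH2Cl2 at 0 °C converts both vinylogous acid units into vinylogous acid chlorides, giving 2,5-dichloro-3,6-bis[5-(3-methylbut-2-en-1-yl)-1H-indol-3-yl]-1,4-benzoquinone F2. Cold aqueous NaOH (2 equiv, THF, 0 °C, then HCl) replaces a single chloride, because the hydroxyquinone anion resists the second substitution, giving 2-chloro-5-hydroxy-3,6-bis[5-(3-methylbut-2-en-1-yl)-1H-indol-3-yl]-1,4-benzoquinone F3. Displacement of the remaining chloride by hydrogen peroxide (30% H2O2, NaHCO3, THF/H2O, 0 °C) returns to the route at 21. Halide displacement from halo-1,4-benzoquinones by hydrogen peroxide is an established reaction.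

2. Step 4 (key step). Self-condensation of the liberated aminoketone may compete with enaminone formation, and cyclodehydration onto the hindered aryl ketone may stall on one or both sides. The fallback forms the same two pyrrole rings with reversed bond order (C3–C3a first). It sets out from the dilithio arene 4 (made from 2 as in step 2), which is quenched with DMF to give 2,3,5,6-tetramethoxyterephthalaldehyde F4. Henry condensation with nitromethane (NH4OAc, AcOH, 100 °C) gives 1,4-bis[(E)-2-nitrovinyl]-2,3,5,6-tetramethoxybenzene F5. Heating F5 with 8 and NH4OAc in EtOH forms 3-aminocyclohex-2-en-1-one F6 in the flask. Its α-carbon adds to each nitroalkene, nitrogen then closes onto the nitronate carbon and the nitrogen of the nitro group is lost (Grob–Camenzind-type pyrrole synthesis). This gives the 3-aryl-4-oxo-tetrahydroindoles and rejoins the route at 10.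

3. Step 2. The second bromine–lithium exchange may be incomplete, the dianion may be protonated, or acylation may stop after one side. The fallback avoids organolithium species and sets out from 2. Twofold Stille coupling with tributyl(1-ethoxyvinyl)stannane (Pd(PPh3)4, toluene, 110 °C) gives 1,4-bis(1-ethoxyvinyl)-2,3,5,6-tetramethoxybenzene F7. N-Bromosuccinimide in THF/H2O at 0 °C converts each enol ether into a bromomethyl ketone, giving 1,4-bis(bromoacetyl)-2,3,5,6-tetramethoxybenzene F8. NaN3 in acetone/H2O gives 1,4-bis(azidoacetyl)-2,3,5,6-tetramethoxybenzene F9. Hydrogenation in the presence of HCl (H2, Pd/C, MeOH, HCl) traps the amine as its salt and comes back to the route at 7.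

**Further compounds**

F1 | step 13 | cochliodinol, 2,5-dihydroxy-3,6-bis[5-(3-methylbut-2-en-1-yl)-1H-indol-3-yl]-1,4-benzoquinone | OC1=C(c2c[nH]c3ccc(CC=C(C)C)cc23)C(=O)C(O)=C(c2c[nH]c3ccc(CC=C(C)C)cc23)C1=O
F2 | step 13 | 2,5-dichloro-3,6-bis[5-(3-methylbut-2-en-1-yl)-1H-indol-3-yl]-1,4-benzoquinone | ClC1=C(c2c[nH]c3ccc(CC=C(C)C)cc23)C(=O)C(Cl)=C(c2c[nH]c3ccc(CC=C(C)C)cc23)C1=O
F3 | step 13 | 2-chloro-5-hydroxy-3,6-bis[5-(3-methylbut-2-en-1-yl)-1H-indol-3-yl]-1,4-benzoquinone | ClC1=C(c2c[nH]c3ccc(CC=C(C)C)cc23)C(=O)C(O)=C(c2c[nH]c3ccc(CC=C(C)C)cc23)C1=O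
F4 | step 4 | 2,3,5,6-tetramethoxyterephthalaldehyde | COc1c(OC)c(C=O)c(OC)c(OC)c1C=O
F5 | step 4 | 1,4-bis[(E)-2-nitrovinyl]-2,3,5,6-tetramethoxybenzene | COc1c(OC)c(/C=C/[N+](=O)[O-])c(OC)c(OC)c1/C=C/[N+](=O)[O-]
F6 | step 4 | 3-aminocyclohex-2-en-1-one | NC1=CC(=O)CCC1
F7 | step 2 | 1,4-bis(1-ethoxyvinyl)-2,3,5,6-tetramethoxybenzene | CCOC(=C)c1c(OC)c(OC)c(C(=C)OCC)c(OC)c1OC
F8 | step 2 | 1,4-bis(bromoacetyl)-2,3,5,6-tetramethoxybenzene | COc1c(OC)c(C(=O)CBr)c(OC)c(OC)c1C(=O)CBr
F9 | step 2 | 1,4-bis(azidoacetyl)-2,3,5,6-tetramethoxybenzene | COc1c(OC)c(C(=O)CN=[N+]=[N-])c(OC)c(OC)c1C(=O)CN=[N+]=[N-]
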